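The plan opens the 2-pyrone ring at its O1–C6 bond. Ring atoms O1, C6=C5 and C4–OH make up a vinylogous acid, which read backwards is an ynone: C4 becomes a ketone, C5 and C6 an alkyne, and lactone carbon C2 a tert-butyl ester whose α-carbon C3 already carries the arylmethyl group. One gold(I)-catalysed operation ties the ester carbonyl oxygen to the remote alkyne carbon, expels isobutene and leaves the aromatic 4-hydroxy-2-pyrone, all without base, so the aryl methyl ketone is not disturbed. Precursor 17 arises by C-benzylation of an ynone β-keto ester (from (S)-propylene oxide) with an acetylbenzyl bromide (from 5-hydroxyvanillin); MOM and TBS groups then fall in one acid step.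

Key step: step 10

Remark on the chemistry: arene locants follow the target throughout (C1 one-carbon arm, C2 acetyl, C3 and C4 protected phenols, C5 methoxy, C6 hydrogen). Compound 14 is drawn as the open hydroxy ketone although it may rest partly as its cyclic hemiketal, and 17 is used as the mixture of its C2 epimers and enol form.

Step 1
Reactants: 1 (S)-propylene oxide; 2 lithium acetylide ethylenediamine complex
Product: 3 (2S)-pent-4-yn-2-ol
Conditions: DMSO, 0 °C to rt; then H2O
Reagents that add atoms: none
Why: Alkynylation of a terminal epoxide: the acetylide attacks the unsubstituted CH2 carbon in an SN2 opening, no bond to the stereocentre is touched, and the S configuration of 1 passes unchanged into 3, where it becomes the only stereocentre of the target.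

Step 2
Reactants: 3 (2S)-pent-4-yn-2-ol
Product: 4 tert-butyl(dimethyl)[(2S)-pent-4-yn-2-yloxy]silane
Conditions: TBSCl, imidazole, DMF, rt
Reagents that add atoms: tert-butyldimethylsilyl chloride (TBSCl), CC(C)(C)[Si](C)(C)Cl
Why: Imidazole-promoted silylation of a secondary alcohol is routine, and the bulky TBS ether withstands the organolithium and enolate steps and later keeps this oxygen from adding to the gold-activated alkyne.

Step 3
Reactants: 4 tert-butyl(dimethyl)[(2S)-pent-4-yn-2-yloxy]silane
Product: 6 methyl (5S)-5-(tert-butyldimethylsilyloxy)hex-2-ynoate, via lithium acetylide 5 (not isolated)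
Conditions: n-BuLi, THF, −78 °C; ClCO2Me, −78 to 0 °C
Reagents that add atoms: methyl chloroformate, COC(=O)Cl
Why: Deprotonation of the terminal alkyne and C-acylation of the lithium acetylide with a chloroformate (alkoxycarbonylation) is a standard route to alk-2-ynoates and does not affect the silyl ether.

Step 4
Reactants: 6 methyl (5S)-5-(tert-butyldimethylsilyloxy)hex-2-ynoate; 7 tert-butyl acetate
Product: 9 tert-butyl (7S)-7-(tert-butyldimethylsilyloxy)-3-oxooct-4-ynoate, via lithium enolate of tert-butyl acetate 8 (not isolated)
Conditions: LDA (2.5 equiv), 7 (2.5 equiv), THF, −78 °C; then 6, −78 °C; AcOH quench at −78 °C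
Reagents that add atoms: none
Why: Crossed Claisen condensation: the hard lithium enolate of tert-butyl acetate, which hardly self-condenses at −78 °C, adds to the ester carbonyl rather than to the alkyne, a second equivalent stores the product as its unreactive enolate, and the cold acidic quench avoids base-induced loss of the silyloxy group.

Step 5
Reactants: 10 5-hydroxyvanillin (3,4-dihydroxy-5-methoxybenzaldehyde)
Product: 11 5-methoxy-3,4-bis(methoxymethoxy)benzaldehyde
Conditions: MOMCl, i-Pr2NEt, CH2Cl2, 0 °C to rt
Reagents that add atoms: chloromethyl methyl ether (MOMCl), COCCl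
Why: Base-mediated O-alkylation of both phenols (acetal protection); MOM ethers are chosen because they steer the lithiation of step 7, resist bases and gold(I), and leave together with the TBS group in acid, so no hydrogenation is needed near the pyrone C5=C6 bond and the aryl ketone.

Step 6
Reactants: 11 5-methoxy-3,4-bis(methoxymethoxy)benzaldehyde
Product: 12 [5-methoxy-3,4-bis(methoxymethoxy)phenyl]methanol
Conditions: NaBH4, MeOH, 0 °C
Reagents that add atoms: none
Why: Borohydride reduction of an aromatic aldehyde is chemoselective and gives the benzylic alcohol that serves first as a directing group and then as the precursor of the leaving group.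

Step 7
Reactants: 12 [5-methoxy-3,4-bis(methoxymethoxy)phenyl]methanol
Product: 14 1-[6-(hydroxymethyl)-4-methoxy-2,3-bis(methoxymethoxy)phenyl]ethan-1-one, via dilithio species 13 (not isolated)
Conditions: n-BuLi (2.3 equiv), THF, 0 °C; MeC(O)N(OMe)Me, −78 to 0 °C; AcOH quench
Reagents that add atoms: N-methoxy-N-methylacetamide, CC(=O)N(C)OC
Why: Directed ortho-metalation followed by a Weinreb ketone synthesis: after O-deprotonation the second equivalent of n-BuLi is guided to C2–H, which lies between the lithium alkoxide arm and the bidentate 3-OMOM group (a stronger director than the 5-OMe group next to C6–H, whose methyl is pushed towards C6 by the 4-substituent), and the chelated tetrahedral adduct of the amide stops the acylation at the ketone.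

Step 8
Reactants: 14 1-[6-(hydroxymethyl)-4-methoxy-2,3-bis(methoxymethoxy)phenyl]ethan-1-one
Product: 15 1-[6-(bromomethyl)-4-methoxy-2,3-bis(methoxymethoxy)phenyl]ethan-1-one
Conditions: CBr4, PPh3, CH2Cl2, 0 °C; short silica plug, used at once
Reagents that add atoms: carbon tetrabromide, BrC(Br)(Br)Br
Why: Appel reaction: the primary benzylic alcohol is activated as an alkoxyphosphonium ion and displaced by bromide under essentially neutral conditions that spare the MOM acetals and the ketone, and any hemiketal form drains through the open form.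

Step 9
Reactants: 9 tert-butyl (7S)-7-(tert-butyldimethylsilyloxy)-3-oxooct-4-ynoate; 15 1-[6-(bromomethyl)-4-methoxy-2,3-bis(methoxymethoxy)phenyl]ethan-1-one
Product: 17 tert-butyl (7S)-2-{[2-acetyl-5-methoxy-3,4-bis(methoxymethoxy)phenyl]methyl}-7-(tert-butyldimethylsilyloxy)-3-oxooct-4-ynoate (both C2 epimers), via sodium enolate 16 (not isolated)
Conditions: 9 (1.2 equiv), NaH (1.15 equiv), THF, 0 °C; then 15 (1.0 equiv), 0 °C to rt
Reagents that add atoms: none
Why: Acetoacetic-ester-type C-alkylation: the chelated sodium enolate is a soft carbon nucleophile that reacts fast with the activated benzylic bromide, all hydride is consumed before 15 is added so the methyl ketone never meets a strong base, a slight excess of 9 limits double alkylation, and the new C2 centre forms without control, which does not matter because it vanishes in step 10.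

Step 10
Reactants: 17 tert-butyl (7S)-2-{[2-acetyl-5-methoxy-3,4-bis(methoxymethoxy)phenyl]methyl}-7-(tert-butyldimethylsilyloxy)-3-oxooct-4-ynoate
Product: 18 3-{[2-acetyl-5-methoxy-3,4-bis(methoxymethoxy)phenyl]methyl}-6-[(2S)-2-(tert-butyldimethylsilyloxy)propyl]-4-hydroxy-2H-pyran-2-one
Conditions: (SPhos)AuNTf2 (5 mol %), MeNO2/AcOH 4:1, rt
Reagents that add atoms: none
Why: The cationic gold(I) centre binds the chain C4≡C5 alkyne, and the carbonyl oxygen of the tert-butyl ester, held close by the 1,3-dicarbonyl unit, adds anti to the β-carbon of the ynone (chain C5, pyrone C6), forming O1–C6. The resulting oxocarbenium ion loses its tert-butyl group as isobutene, which makes the addition irreversible, and protodeauration (helped by AcOH) followed by enolisation gives the aromatic 4-hydroxy-2-pyrone. The closest known reaction type is the gold(I)-catalysed cycloisomerisation of tert-butyl 3-oxoalk-4-ynoates, 2-alkylated ones included, to 4-hydroxy-2-pyrones. The single ring closes in the 6-endo-dig mode, since the 5-exo-dig alternative would need attack at the electron-rich α-carbon and is ruled out by the polarisation of the ynone. No stereocentre is made: the labile C2 centre becomes sp2, so both epimers and the enol of 17 converge on 18, and the remote silyloxy-bearing S centre is untouched. The ester oxygen must win over the homopropargylic oxygen, the acetyl oxygen and the electron-rich arene, which is secured by the bulky and weakly nucleophilic OTBS group, by the large rings the other two would have to form, and by the absence of base, which keeps the methyl ketone and C2 out of aldol chemistry.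

Step 11
Reactants: 18 3-{[2-acetyl-5-methoxy-3,4-bis(methoxymethoxy)phenyl]methyl}-6-[(2S)-2-(tert-butyldimethylsilyloxy)propyl]-4-hydroxy-2H-pyran-2-one
Product: 19 penicanesin D
Conditions: 3 M aq HCl, THF, 40 °C, argon
Reagents that add atoms: none
Why: Acid-catalysed hydrolysis removes the two aryl MOM acetals and the secondary silyl ether under one set of conditions to which the pyrone, the catechol (kept under argon), the ketone and the non-ionisable secondary carbinol centre are inert, so the S configuration is retained.

Compound list
1 | (S)-propylene oxide, (2S)-2-methyloxirane | C[C@H]1CO1 | starting material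
2 | lithium acetylide ethylenediamine complex | [Li]C#C.NCCN | starting material
3 | (2S)-pent-4-yn-2-ol | C#CC[C@H](C)O | intermediate
4 | tert-butyl(dimethyl)[(2S)-pent-4-yn-2-yloxy]silane | C#CC[C@H](C)O[Si](C)(C)C(C)(C)C | intermediate
5 | [(4S)-4-(tert-butyldimethylsilyloxy)pent-1-yn-1-yl]lithium | [Li]C#CC[C@H](C)O[Si](C)(C)C(C)(C)C | intermediate
6 | methyl (5S)-5-(tert-butyldimethylsilyloxy)hex-2-ynoate | COC(=O)C#CC[C@H](C)O[Si](C)(C)C(C)(C)C | intermediate
7 | tert-butyl acetate | CC(=O)OC(C)(C)C | starting material
8 | lithium enolate of tert-butyl acetate | C=C(O[Li])OC(C)(C)C | intermediate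
9 | tert-butyl (7S)-7-(tert-butyldimethylsilyloxy)-3-oxooct-4-ynoate | CC(C)(C)OC(=O)CC(=O)C#CC[C@H](C)O[Si](C)(C)C(C)(C)C | intermediate
10 | 5-hydroxyvanillin (3,4-dihydroxy-5-methoxybenzaldehyde) | COc1cc(C=O)cc(O)c1O | starting material
11 | 5-methoxy-3,4-bis(methoxymethoxy)benzaldehyde | COc1cc(C=O)cc(OCOC)c1OCOC | intermediate
12 | [5-methoxy-3,4-bis(methoxymethoxy)phenyl]methanol | COc1cc(CO)cc(OCOC)c1OCOC | intermediate
13 | lithium [2-lithio-5-methoxy-3,4-bis(methoxymethoxy)phenyl]methanolate | COc1cc(CO[Li])c([Li])c(OCOC)c1OCOC | intermediate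
14 | 1-[6-(hydroxymethyl)-4-methoxy-2,3-bis(methoxymethoxy)phenyl]ethan-1-one | COc1cc(CO)c(C(C)=O)c(OCOC)c1OCOC | intermediate
15 | 1-[6-(bromomethyl)-4-methoxy-2,3-bis(methoxymethoxy)phenyl]ethan-1-one | COc1cc(CBr)c(C(C)=O)c(OCOC)c1OCOC | intermediate
16 | sodium enolate of 9 | [Na+].CC(C)(C)OC(=O)[CH-]C(=O)C#CC[C@H](C)O[Si](C)(C)C(C)(C)C | intermediate
17 | tert-butyl (7S)-2-{[2-acetyl-5-methoxy-3,4-bis(methoxymethoxy)phenyl]methyl}-7-(tert-butyldimethylsilyloxy)-3-oxooct-4-ynoate, both C2 epimers | COc1cc(CC(C(=O)OC(C)(C)C)C(=O)C#CC[C@H](C)O[Si](C)(C)C(C)(C)C)c(C(C)=O)c(OCOC)c1OCOC | intermediate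
18 | 3-{[2-acetyl-5-methoxy-3,4-bis(methoxymethoxy)phenyl]methyl}-6-[(2S)-2-(tert-butyldimethylsilyloxy)propyl]-4-hydroxy-2H-pyran-2-one | COc1cc(Cc2c(O)cc(C[C@H](C)O[Si](C)(C)C(C)(C)C)oc2=O)c(C(C)=O)c(OCOC)c1OCOC | intermediate
19 | penicanesin D, 3-[(2-acetyl-3,4-dihydroxy-5-methoxyphenyl)methyl]-4-hydroxy-6-[(2S)-2-hydroxypropyl]-2H-pyran-2-one | COc1cc(Cc2c(O)cc(C[C@H](C)O)oc2=O)c(C(C)=O)c(O)c1O | target

Total step count: 11.
Longest linear sequence: 7 steps (steps 1–4 then 9–11, or equally steps 5–8 then 9–11).

Steps most likely to fail

Step 10. The cationic catalyst may be tied up by the acetal and ketone oxygens of the arene. Alternatively, the activated alkyne may be intercepted by the electron-rich ring, so that ring closure stalls or strays. The fallback reverses the order of ring closure and benzylation; it sets out from 9 and 14 and comes back at 18. Keto ester 9, the unbranched parent of this substrate class, would be cycloisomerised with the same type of gold(I) catalyst to 6-[(2S)-2-(tert-butyldimethylsilyloxy)propyl]-4-hydroxy-2H-pyran-2-one F1. Alcohol 14 would be oxidised with MnO2 in CH2Cl2 to 2-acetyl-5-methoxy-3,4-bis(methoxymethoxy)benzaldehyde F2. The two would then be joined at the nucleophilic pyrone C3 by a proline-catalysed Knoevenagel condensation to the 3-arylmethylidenepyran-2,4-dione F3. A Hantzsch ester in the same flask reduces this by conjugate hydride transfer to 18. This three-component reductive alkylation is C-selective because no O-alkylating agent is present.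

Step 9. O-alkylation may compete, the enolate may add in conjugate fashion to the ynone of freshly formed product, or base may induce loss of silanolate from the propargylic position. The fallback makes the chain C2–C3 bond last, by decarboxylative acylation under soft enolisation; it sets out from 15 and 4 and comes back at 17. Bromide 15 would alkylate the sodium salt of commercial benzyl tert-butyl malonate (NaH, THF) to 1-benzyl 3-tert-butyl 2-{[2-acetyl-5-methoxy-3,4-bis(methoxymethoxy)phenyl]methyl}propanedioate F4. Hydrogenolysis of the benzyl ester (H2, Pd/C, EtOAc), with no alkyne yet present, would give 2-{[2-acetyl-5-methoxy-3,4-bis(methoxymethoxy)phenyl]methyl}-3-tert-butoxy-3-oxopropanoic acid F5. Alkyne 4 would be lithiated and carboxylated (n-BuLi, then CO2) to (5S)-5-(tert-butyldimethylsilyloxy)hex-2-ynoic acid F6. This acid would be activated with carbonyldiimidazole as (5S)-5-(tert-butyldimethylsilyloxy)-1-(imidazol-1-yl)hex-2-yn-1-one F7. The magnesium enolate of the half ester (MgCl2, Et3N, MeCN) would attack the acyl imidazole, and loss of CO2 would give 17 without the methyl ketone meeting a strong base.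

Step 7. The lithiation may discriminate incompletely between the two ring C–H bonds, or the acyl donor may transfer a proton to the hindered aryllithium. The fallback fixes the site with a halogen and brings in the acetyl group by cross-coupling; it sets out from 10 and comes back at 14.
- One equivalent each of base and MOMCl would protect the more acidic 4-OH (para to the aldehyde) to give 3-hydroxy-5-methoxy-4-(methoxymethoxy)benzaldehyde F8.
- Amine-catalysed ortho-bromination of the free phenol (NBS, cat. i-Pr2NH, CH2Cl2) should place bromine at C2, the only open position ortho to the 3-OH and also para to the methoxy group, giving 2-bromo-3-hydroxy-5-methoxy-4-(methoxymethoxy)benzaldehyde F9.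
- A second MOM protection would give 2-bromo-5-methoxy-3,4-bis(methoxymethoxy)benzaldehyde F10.
- NaBH4 reduction would give [2-bromo-5-methoxy-3,4-bis(methoxymethoxy)phenyl]methanol F11.
- Stille coupling with tributyl(1-ethoxyvinyl)stannane (PdCl2(PPh3)2, toluene, 100 °C) would give [2-(1-ethoxyethenyl)-5-methoxy-3,4-bis(methoxymethoxy)phenyl]methanol F12.
- Brief treatment of this enol ether with cold dilute acid should hydrolyse it to 14 well before the MOM ethers react.

Further compounds
F1 | step 10 | 6-[(2S)-2-(tert-butyldimethylsilyloxy)propyl]-4-hydroxy-2H-pyran-2-one | O=c1cc(O)cc(C[C@H](C)O[Si](C)(C)C(C)(C)C)o1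
F2 | step 10 | 2-acetyl-5-methoxy-3,4-bis(methoxymethoxy)benzaldehyde | COc1cc(C=O)c(C(C)=O)c(OCOC)c1OCOC
F3 | step 10 | 3-{[2-acetyl-5-methoxy-3,4-bis(methoxymethoxy)phenyl]methylidene}-6-[(2S)-2-(tert-butyldimethylsilyloxy)propyl]pyran-2,4-dione (alkene geometry not defined) | COc1cc(C=C2C(=O)C=C(C[C@H](C)O[Si](C)(C)C(C)(C)C)OC2=O)c(C(C)=O)c(OCOC)c1OCOC
F4 | step 9 | 1-benzyl 3-tert-butyl 2-{[2-acetyl-5-methoxy-3,4-bis(methoxymethoxy)phenyl]methyl}propanedioate (racemic) | COc1cc(CC(C(=O)OCc2ccccc2)C(=O)OC(C)(C)C)c(C(C)=O)c(OCOC)c1OCOC
F5 | step 9 | 2-{[2-acetyl-5-methoxy-3,4-bis(methoxymethoxy)phenyl]methyl}-3-tert-butoxy-3-oxopropanoic acid (racemic) | COc1cc(CC(C(=O)O)C(=O)OC(C)(C)C)c(C(C)=O)c(OCOC)c1OCOC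
F6 | step 9 | (5S)-5-(tert-butyldimethylsilyloxy)hex-2-ynoic acid | OC(=O)C#CC[C@H](C)O[Si](C)(C)C(C)(C)C
F7 | step 9 | (5S)-5-(tert-butyldimethylsilyloxy)-1-(imidazol-1-yl)hex-2-yn-1-one | O=C(C#CC[C@H](C)O[Si](C)(C)C(C)(C)C)n1ccnc1
F8 | step 7 | 3-hydroxy-5-methoxy-4-(methoxymethoxy)benzaldehyde | COCOc1c(O)cc(C=O)cc1OC
F9 | step 7 | 2-bromo-3-hydroxy-5-methoxy-4-(methoxymethoxy)benzaldehyde | COCOc1c(OC)cc(C=O)c(Br)c1O
F10 | step 7 | 2-bromo-5-methoxy-3,4-bis(methoxymethoxy)benzaldehyde | COCOc1c(OC)cc(C=O)c(Br)c1OCOC
F11 | step 7 | [2-bromo-5-methoxy-3,4-bis(methoxymethoxy)phenyl]methanol | COCOc1c(OC)cc(CO)c(Br)c1OCOC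
F12 | step 7 | [2-(1-ethoxyethenyl)-5-methoxy-3,4-bis(methoxymethoxy)phenyl]methanol | CCOC(=C)c1c(CO)cc(OC)c(OCOC)c1OCOC
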